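The readings are calculated with made-up constants, noise included.

The pitfall with a halved catalyst charge was to read a steep fall in rate as the order of the catalyst itself.

| flask | substrate | partner | free catalyst | time |
|---|---|---|---|---|
| theta | 0.600 M | 1.50 M | 0.0600 M |  |
| epsilon | 0.240 M | 1.14 M | 0.0600 M |  |
| gamma | 0.600 M | 1.50 M | 0.0300 M |  |
| zeta | 1.20 M | 1.50 M | 0.0600 M |  |
| delta | 0.600 M | 1.50 M | 0.0600 M | 840 min |

| theta run: time / min | theta run: [target] / M | epsilon run: time / min | epsilon run: [target] / M | gamma run: time / min | gamma run: [target] / M | zeta run: time / min | zeta run: [target] / M |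
|---|---|---|---|---|---|---|---|
| 5.0 | 0.036 | 5.0 | 0.013 | 5.0 | 0 | 5.0 | 0.060 |
| 15 | 0.079 | 15 | 0.040 | 15 | 0.020 | 15 | 0.149 |
| 29 | 0.145 | 29 | 0.067 | 29 | 0.043 | 29 | 0.247 |
| 46 | 0.195 | 46 | 0.092 | 46 | 0.059 | 46 | 0.331 |
| 66 | 0.237 | 66 | 0.103 | 66 | 0.090 | 66 | 0.406 |
| 88 | 0.244 | 88 | 0.131 | 88 | 0.094 | 88 | 0.430 |
| 110 | 0.278 | 110 | 0.133 | 110 | 0.102 | 110 | 0.421 |
| 140 | 0.314 | 140 | 0.149 | 140 | 0.123 | 140 | 0.422 |

(each reading ± 0.009 M)

- Overall: substrate + partner -> target, with free catalyst as catalyst.
- Constant volume, constant temperature.
- The analysis sees a species whether free or bound.
- "The second partner" is partner.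
- An order is taken over about fifteen percent of the charge, up and down.

- apparent order in [free catalyst] of the starting rate, round the charge of the theta run (the rate where two percent of its substrate have turned into target)
- apparent order in [partner] of the starting rate, round the charge of the theta run (the rate where two percent of its substrate have turned into target)
- target in the delta run at 840 min, as a share of the substrate charged

I turned the settings one after the other. For catalyst, a rate in step with the charge gives order one, which was the zero of my scale. Over the readings at 15 min, 29 min and 46 min, theta made 3.43 times gamma's target, more than the charges predict. I let the rate follow the charge minus a fixed amount. That gave 0.0177 M, read with the scatter of these readings. I called this the dead charge, catalyst charged that turns nothing over. The usual term is catalyst poisoning. The order is then the charge over the live charge, so theta's was 1.42.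

For substrate, order one predicts that doubling the charge doubles the rate. At 15 min, zeta had 1.89 times theta's target, so I kept order one.

For partner, order one would have cut epsilon below its substrate share of 0.400. Over the readings at 15 min, 29 min and 46 min, epsilon made 0.475 of theta's target, so I took an order near zero.

For the yield, theta's last reading was already 52.3% of its substrate, and zeta read 0.430 M, 0.421 M and 0.422 M at its end. I expected delta little above that share.

The forecast gave order 1.8 in catalyst, order 0 in partner and 65% for delta, and of zeta's stop it said “So the catalyst dies”. My catalyst order was lower, and my yield, near 52.3%, was lower too.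

The flask gave order 1.5 in catalyst, order 0.068 in partner and 51.8% for delta.

    free catalyst + substrate ⇌ catalyst-substrate complex (0.2868 M⁻¹ min⁻¹, 0.2556 min⁻¹)
    catalyst-substrate complex + partner → target + free catalyst (4.002 M⁻¹ min⁻¹)
    2 partner → lost reagent (0.04380 M⁻¹ min⁻¹)
    free catalyst + impurity → spent catalyst

The steep catalyst order came from the impurity. The dead charge of 0.0177 M had given 1.42 against the 1.5 found. With no dead charge my rule gives order one, and without the turning of free catalyst and impurity into spent catalyst the order fell from 1.5 to 1.0.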